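**Retrosynthetic overview**
- The carbocycle is closed last, at the C7–C8 bond (chromenone numbering): a diketonate carbon attacks the ester on pyran C6 (Dieckmann), in the same flask in which the acetyl group is C-acylated with 3-phenylpropanoyl chloride.
- The 2,2-dimethyl-2H-pyran ring is made before that, from an α-keto ester and 3-methylbut-2-enal by aldol condensation and oxa-6π electrocyclisation.
- The α-keto ester comes from an aldehyde by Horner–Wadsworth–Emmons homologation; aldehyde and acetyl group both come from a quaternary β-keto ester.
- The C5 stereocentre is set first, by auxiliary-controlled prenylation of the valine-derived enamine of ethyl 2-methylacetoacetate.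
- Enabling feature: in the monocyclic precursor the ester carbon on pyran C6 and the quaternary carbon on pyran C5 are held cis on the ring C5=C6 double bond, so the acetyl carbon sits six atoms from the ester carbonyl.

Key step: step 8

Assumption: for the D-valine-derived enamine the toluene/HMPA protocol is taken to open the face that leads to (R)-6; if the sense proves opposite, step 2 is run with tert-butyl L-valinate.

**Step 1**
Reactants: 1 ethyl 2-methyl-3-oxobutanoate; 2 tert-butyl D-valinate
Product: 3 ethyl (2Z)-3-{[(2R)-1-tert-butoxy-3-methyl-1-oxobutan-2-yl]amino}-2-methylbut-2-enoate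
Conditions: BF3·OEt2 (cat.), toluene, reflux, azeotropic removal of water
Reagents that add atoms: none
Why: Acid-catalysed condensation of the primary amine with the ketone of the β-keto ester (enamine formation) should give the conjugated, hydrogen-bonded (Z)-enamino ester without touching the valine stereocentre.

**Step 2**
Reactants: 3 the enamino ester; 4 1-bromo-3-methylbut-2-ene
Product: 6 ethyl (2R)-2-acetyl-2,5-dimethylhex-4-enoate, via alkylated ketimine 5 (not isolated)
Conditions: LiN(i-Pr)2, toluene, −78 °C; HMPA (1 equiv), 4, −78 → −55 °C; then 1 M HCl, 25 °C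
Reagents that add atoms: water, O
Why: Chiral-enamine alkylation: the lithium aza-enolate is held rigid by N–Li–O chelation to the valinate ester, whose isopropyl group lies out of the chelate plane and so differentiates the two faces; in toluene/HMPA the allylic bromide (SN2 at its primary carbon) should enter from the Re face and set the quaternary centre as (R); mild acid then hydrolyses the imine and returns the auxiliary.

**Step 3**
Reactants: 6 the quaternary β-keto ester
Product: 7 (3S)-3-(hydroxymethyl)-3,6-dimethylhept-5-en-2-ol (both C2 epimers)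
Conditions: LiAlH4, THF, 0 → 25 °C
Reagents that add atoms: none
Why: Hydride reduction of ester and ketone should give the diol; the new carbinol centre is reoxidised later and the quaternary centre has no acidic hydrogen, so it cannot epimerise.

**Step 4**
Reactants: 7 the diol
Product: 8 (2S)-2-acetyl-2,5-dimethylhex-4-enal
Conditions: Dess–Martin periodinane (2.4 equiv), CH2Cl2, 0 → 25 °C
Reagents that add atoms: none
Why: Dess–Martin oxidation of the primary and the secondary alcohol should give the non-enolisable β-keto aldehyde under near-neutral conditions that avoid retro-Claisen cleavage.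

**Step 5**
Reactants: 8 the keto aldehyde; 9 methyl 2-(dimethoxyphosphoryl)-2-methoxyacetate
Product: 10 methyl (4S)-4-acetyl-2-methoxy-4,7-dimethylocta-2,6-dienoate (E/Z mixture at C2=C3)
Conditions: 9, LiN(SiMe3)2, THF, −78 °C; then 8, −78 → 0 °C
Reagents that add atoms: none
Why: Horner–Wadsworth–Emmons olefination should occur only at the aldehyde (the hindered methyl ketone is far less reactive) and attaches the future C8a and C8 as the enol ether of an α-keto ester.

**Step 6**
Reactants: 10 the α-methoxy acrylate
Product: 11 methyl (4S)-4-acetyl-4,7-dimethyl-2-oxooct-6-enoate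
Conditions: 2 M HCl, THF, 25 → 40 °C
Reagents that add atoms: water, O
Why: Acid hydrolysis of the enol ether (protonation at the β-carbon, collapse of the hemiketal) should release the α-keto ester; dilute acid at this temperature should leave the trisubstituted alkene intact.

**Step 7**
Reactants: 11 the α-keto ester; 12 3-methylbut-2-enal
Product: 16 methyl 5-[(3S)-3,6-dimethyl-2-oxohept-5-en-3-yl]-2,2-dimethyl-2H-pyran-6-carboxylate, via lithium aldolate 13 (not isolated), via allylic mesylate 14 (not isolated), via dienone 15 (not isolated)
Conditions: LiN(SiMe3)2 (1.05 equiv), THF, −78 °C; 12; MsCl, −78 → 0 °C; DBU, 0 → 40 °C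
Reagents that add atoms: none
Why: One equivalent of base removes only the far more acidic methylene next to the α-keto ester, the enolate adds 1,2 to the enal (aldol), mesylation and E1cB elimination give the cross-conjugated dienone, and oxa-6π electrocyclisation should close the 2H-pyran, the neighbouring quaternary carbon pushing the dienyl chain to the carbonyl side as ring closure requires.

**Step 8**
Reactants: 16 the pyran keto ester; 17 3-phenylpropanoyl chloride
Product: 19 (5S)-8-hydroxy-2,2,5-trimethyl-5-(3-methylbut-2-en-1-yl)-7-(3-phenylpropanoyl)-2H-chromen-6(5H)-one, via β-diketone 18 (not isolated)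
Conditions: MgBr2·OEt2 (2.5 equiv), i-Pr2NEt (3 equiv), 17 (1.05 equiv), CH2Cl2, 0 → 25 °C; then KOt-Bu (4 equiv), THF, 0 → 40 °C; 1 M HCl work-up
Reagents that add atoms: none
Why: Soft enolisation (magnesium chelation, amine base) forms the enolate of the acetyl group, the only enolisable position of 16, which is C-acylated by the acid chloride to β-diketone 18 (crossed Claisen acylation); KOt-Bu then gives the diketonate, whose central carbon attacks the ester on pyran C6 and expels methoxide (Dieckmann condensation), the closest known reaction type being the base-mediated cyclisation of 5,7-dioxo esters to 2-acylcyclohexane-1,3-diones. The carbocycle closes in a 6-(enolexo)-exo-trig mode, helped by the cis placement of ester and nucleophile on the ring C5=C6 double bond and by the gem-disubstituent effect of the quaternary carbon. No new stereocentre is formed, and the existing quaternary centre has no α-hydrogen, so it is carried through unchanged. The step needs C- over O-acylation and the six-membered ring over any other: enol ester or enol lactone formed by O-attack reverts under the alkoxide conditions while the triketone is drained off as its stabilised enolate, and conjugate addition to the dienoate would give a bridgehead alkene. Because the acid chloride reacts before the ester, the ring-closing event is the C7–C8 bond.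

**Compound list**
1 | ethyl 2-methyl-3-oxobutanoate | CCOC(=O)C(C)C(C)=O | starting material
2 | tert-butyl D-valinate | CC(C)[C@@H](N)C(=O)OC(C)(C)C | starting material
3 | ethyl (2Z)-3-{[(2R)-1-tert-butoxy-3-methyl-1-oxobutan-2-yl]amino}-2-methylbut-2-enoate | CCOC(=O)/C(C)=C(C)\N[C@H](C(C)C)C(=O)OC(C)(C)C | intermediate
4 | 1-bromo-3-methylbut-2-ene | CC(C)=CCBr | starting material
5 | ethyl (2R)-2-{N-[(2R)-1-tert-butoxy-3-methyl-1-oxobutan-2-yl]ethanimidoyl}-2,5-dimethylhex-4-enoate | CCOC(=O)[C@](C)(CC=C(C)C)C(C)=N[C@H](C(C)C)C(=O)OC(C)(C)C | intermediate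
6 | ethyl (2R)-2-acetyl-2,5-dimethylhex-4-enoate | CCOC(=O)[C@](C)(CC=C(C)C)C(C)=O | intermediate
7 | (3S)-3-(hydroxymethyl)-3,6-dimethylhept-5-en-2-ol | OC[C@](C)(CC=C(C)C)C(C)O | intermediate
8 | (2S)-2-acetyl-2,5-dimethylhex-4-enal | O=C[C@](C)(CC=C(C)C)C(C)=O | intermediate
9 | methyl 2-(dimethoxyphosphoryl)-2-methoxyacetate | COC(C(=O)OC)P(=O)(OC)OC | starting material
10 | methyl (4S)-4-acetyl-2-methoxy-4,7-dimethylocta-2,6-dienoate | COC(=O)C(OC)=C[C@](C)(CC=C(C)C)C(C)=O | intermediate
11 | methyl (4S)-4-acetyl-4,7-dimethyl-2-oxooct-6-enoate | COC(=O)C(=O)C[C@](C)(CC=C(C)C)C(C)=O | intermediate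
12 | 3-methylbut-2-enal | CC(C)=CC=O | starting material
13 | lithium alkoxide of methyl (4S)-4-acetyl-3-(1-hydroxy-3-methylbut-2-en-1-yl)-4,7-dimethyl-2-oxooct-6-enoate | COC(=O)C(=O)C(C([O-])C=C(C)C)[C@](C)(CC=C(C)C)C(C)=O.[Li+] | intermediate
14 | methyl (4S)-4-acetyl-3-[1-(methanesulfonyloxy)-3-methylbut-2-en-1-yl]-4,7-dimethyl-2-oxooct-6-enoate | COC(=O)C(=O)C(C(OS(C)(=O)=O)C=C(C)C)[C@](C)(CC=C(C)C)C(C)=O | intermediate
15 | methyl (3Z,4S)-4-acetyl-4,7-dimethyl-3-(3-methylbut-2-en-1-ylidene)-2-oxooct-6-enoate | COC(=O)C(=O)/C(=C\C=C(C)C)[C@](C)(CC=C(C)C)C(C)=O | intermediate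
16 | methyl 5-[(3S)-3,6-dimethyl-2-oxohept-5-en-3-yl]-2,2-dimethyl-2H-pyran-6-carboxylate | COC(=O)C1=C([C@](C)(CC=C(C)C)C(C)=O)C=CC(C)(C)O1 | intermediate
17 | 3-phenylpropanoyl chloride | O=C(Cl)CCc1ccccc1 | starting material
18 | methyl 5-[(5S)-2,5-dimethyl-6,8-dioxo-10-phenyldec-2-en-5-yl]-2,2-dimethyl-2H-pyran-6-carboxylate | COC(=O)C1=C([C@](C)(CC=C(C)C)C(=O)CC(=O)CCc2ccccc2)C=CC(C)(C)O1 | intermediate
19 | (5S)-8-hydroxy-2,2,5-trimethyl-5-(3-methylbut-2-en-1-yl)-7-(3-phenylpropanoyl)-2H-chromen-6(5H)-one | CC(C)=CC[C@]1(C)C(=O)C(C(=O)CCc2ccccc2)=C(O)C2=C1C=CC(C)(C)O2 | target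

**Totals**
Total step count: 8. Longest linear sequence: 8 steps (1 to 19).

**Steps most likely to fail**

Step 8. The magnesium enolate may be acylated on oxygen or twice, the new β-diketone may be cleaved again (retro-Claisen) before it cyclises, or ring closure may come first and leave an enol ester that the alkoxide only cleaves. The fallback sets out from 16 and reverses the order of the two acylations. LiN(SiMe3)2 in THF (−78 → 25 °C) should cyclise the methyl ketone enolate onto the ester to the bicyclic vinylogous acid (5S)-8-hydroxy-2,2,5-trimethyl-5-(3-methylbut-2-en-1-yl)-2H-chromen-6(5H)-one F5. Treatment with 3-phenylpropanoic acid, dicyclohexylcarbodiimide and 4-(dimethylamino)pyridine in CH2Cl2 should then give the enol ester F6, which the same nucleophilic catalyst moves from oxygen to C7. The route is rejoined at 19.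

Step 2. Face discrimination in the alkylation of the chelated aza-enolate may be poor or of the opposite sense, and N-alkylation may compete. The fallback sets out from 1 and 4 and replaces auxiliary control by enzymatic kinetic resolution. Alkylation with K2CO3 in acetone should give the racemic keto ester F1. A ketoreductase (or baker's yeast) chosen to reduce the (S)-enantiomer converts it into the hydroxy ester F2, and unreacted (R)-keto ester is separated by chromatography. The route is rejoined at 6.

Step 7. Aldol addition at the enolate carbon next to the quaternary centre may be slow or reverse, the enal may self-condense, and the dienone of the wrong geometry may isomerise too slowly to cyclise. The fallback sets out from 11 and uses a neutral enol silane and acid instead of a lithium enolate and base. Me3SiOTf and Et3N should silylate the α-keto ester selectively to the silyl enol ether F3. A Mukaiyama aldol addition to 12 with TiCl4 in CH2Cl2 at −78 °C should give the hydroxy keto ester F4. Warming F4 with pyridinium p-toluenesulfonate in toluene ionises the allylic alcohol, and capture by the enol oxygen closes the pyran. The route is rejoined at 16.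

Further compounds
F1 | step 2 | ethyl 2-acetyl-2,5-dimethylhex-4-enoate (racemate) | CCOC(=O)C(C)(CC=C(C)C)C(C)=O
F2 | step 2 | ethyl (2S)-2-[(1S)-1-hydroxyethyl]-2,5-dimethylhex-4-enoate | CCOC(=O)[C@@](C)(CC=C(C)C)[C@H](C)O
F3 | step 7 | methyl (4S)-4-acetyl-4,7-dimethyl-2-[(trimethylsilyl)oxy]octa-2,6-dienoate | COC(=O)C(O[Si](C)(C)C)=C[C@](C)(CC=C(C)C)C(C)=O
F4 | step 7 | methyl (4S)-4-acetyl-3-(1-hydroxy-3-methylbut-2-en-1-yl)-4,7-dimethyl-2-oxooct-6-enoate | COC(=O)C(=O)C(C(O)C=C(C)C)[C@](C)(CC=C(C)C)C(C)=O
F5 | step 8 | (5S)-8-hydroxy-2,2,5-trimethyl-5-(3-methylbut-2-en-1-yl)-2H-chromen-6(5H)-one | CC(C)=CC[C@]1(C)C(=O)C=C(O)C2=C1C=CC(C)(C)O2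
F6 | step 8 | (5S)-2,2,5-trimethyl-5-(3-methylbut-2-en-1-yl)-6-oxo-5,6-dihydro-2H-chromen-8-yl 3-phenylpropanoate | CC(C)=CC[C@]1(C)C(=O)C=C(OC(=O)CCc3ccccc3)C2=C1C=CC(C)(C)O2
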